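**Retrosynthetic overview**

1. The target is epicatechin 3-O-gallate-(4β→8)-epicatechin 3-O-gallate-(4β→6)-catechin (top, middle and bottom units). The plan rests on ring C of the middle unit (O1–C2–C3–C4–C4a–C8a). Its three adjacent stereocentres C2, C3 and C4 lie next to the aryl oxygen O1 on C8a, so O1–C2 and C3–C4 are cut together as an ortho-quinone methide [4+2].
2. The last operations, read backwards, are global hydrogenolysis (19 O-benzyl groups and one C–Br), galloylation of the two epicatechin 3-OH groups, and C3–Si to C3–OH with retention. Silicon stands in for O3 so that the alkene adds with flavan-3-ol regiochemistry.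
3. The oxadiene comes from an ortho-hydroxy diarylcarbinol. This is cut at C4(middle)–C6(bottom) into a salicylaldehyde and a 6-metalated catechin. Halogenation of benzylated catechin goes to C8, so C8 is capped with bromine first and C6 is iodinated second.
4. The salicylaldehyde is cut at C4(top)–C8(middle) into an epicatechin C4 cation and 3,5-bis(benzyloxy)phenol, which is then formylated ortho to its OH.
5. Ring order: the top and bottom chromans come with the two flavan-3-ols, middle rings A and B come as arenes, and middle ring C is the only ring built, last of all.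

Key step: step 14

Remark (assumption): it cannot be derived on paper which enantiomer of the chiral phosphoric acid reinforces the facial bias of the top unit, so (R)-TRIP is written and its antipode takes its place if that one proves matched.

**Route**

Step 1
Reactants: 1 (−)-epicatechin
Product: 2 5,7,3',4'-tetra-O-benzyl-(−)-epicatechin
Conditions: BnBr (4.4 equiv), K2CO3, DMF, 0 °C to rt
Reagents that add atoms: benzyl bromide BrCc1ccccc1
Why: Williamson etherification, in which K2CO3 deprotonates only the four phenols so the 3-OH stays free, while the mild base and low temperature guard C2 against epimerisation.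

Step 2
Reactants: 2 5,7,3',4'-tetra-O-benzyl-(−)-epicatechin
Product: 3 3-O-TBS-5,7,3',4'-tetra-O-benzylepicatechin
Conditions: TBSOTf, 2,6-lutidine, CH2Cl2, 0 °C
Reagents that add atoms: tert-butyldimethylsilyl triflate CC(C)(C)[Si](C)(C)OS(=O)(=O)C(F)(F)F
Why: Silyl triflate silylation of the axial secondary alcohol, done before C4 is activated so that no acid-labile group is present, marks this oxygen for later galloylation and adds bulk to the α-face.

Step 3
Reactants: 3 3-O-TBS-5,7,3',4'-tetra-O-benzylepicatechin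
Product: 4 4β-(2-ethoxyethoxy)-3-O-TBS-5,7,3',4'-tetra-O-benzylepicatechin
Conditions: DDQ, 2-ethoxyethanol, CH2Cl2, rt
Reagents that add atoms: 2-ethoxyethanol CCOCCO
Why: DDQ benzylic oxidation abstracts hydride from C4 to give the cation stabilised by the 5,7-dibenzyloxy ring A, and the alcohol adds from the β-face, anti to the 3-OTBS and 2-aryl groups.

Step 4
Reactants: 4 4β-(2-ethoxyethoxy)-3-O-TBS-5,7,3',4'-tetra-O-benzylepicatechin; 5 3,5-bis(benzyloxy)phenol
Product: 6 4β-[2-hydroxy-4,6-bis(benzyloxy)phenyl]-3-O-TBS-5,7,3',4'-tetra-O-benzylepicatechin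
Conditions: 5 (4 equiv), TMSOTf (0.2 equiv), CH2Cl2, −78 to −40 °C
Reagents that add atoms: none
Why: Friedel–Crafts capture of the flavan-4-yl cation, in which the excess phenol attacks through a carbon ortho to OH (less crowded than the carbon between the two OBn groups) and from the β-face opposite 3-OTBS and the 2-aryl group, sets top C4 as 3,4-trans.

Step 5
Reactants: 6 4β-[2-hydroxy-4,6-bis(benzyloxy)phenyl]-3-O-TBS-5,7,3',4'-tetra-O-benzylepicatechin
Product: 7 4β-[3-formyl-2-hydroxy-4,6-bis(benzyloxy)phenyl]-3-O-TBS-5,7,3',4'-tetra-O-benzylepicatechin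
Conditions: MgCl2, Et3N, (CH2O)n, THF, reflux; dilute HCl work-up
Reagents that add atoms: paraformaldehyde (as formaldehyde) C=O
Why: Casnati–Skattebøl ortho-formylation delivers formaldehyde inside the magnesium phenoxide complex, so only the one open position ortho to OH (future C4a) reacts and the position between the two OBn groups is left alone.

Step 6
Reactants: 8 (+)-catechin
Product: 9 5,7,3',4'-tetra-O-benzyl-(+)-catechin
Conditions: BnBr (4.4 equiv), K2CO3, DMF, 0 °C to rt
Reagents that add atoms: benzyl bromide BrCc1ccccc1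
Why: Williamson etherification that is selective for the four phenols, as in step 1.

Step 7
Reactants: 9 5,7,3',4'-tetra-O-benzyl-(+)-catechin
Product: 10 3,5,7,3',4'-penta-O-benzyl-(+)-catechin
Conditions: NaH, BnBr, DMF, 0 °C to rt
Reagents that add atoms: benzyl bromide BrCc1ccccc1
Why: Williamson etherification of the alkoxide gives the bottom 3-oxygen a group that is untouched by fluoride and by galloylation and falls only in the last step, so this 3-OH ends up free.

Step 8
Reactants: 10 3,5,7,3',4'-penta-O-benzyl-(+)-catechin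
Product: 11 8-bromo-3,5,7,3',4'-penta-O-benzylcatechin
Conditions: NBS (1.0 equiv), CH2Cl2, −78 °C to rt
Reagents that add atoms: N-bromosuccinimide O=C1CCC(=O)N1Br
Why: Electrophilic aromatic bromination of 5,7-di-O-benzylflavans goes to C8 (between O1 and one OBn) rather than C6 (between two OBn groups), so C8 is deliberately capped here.

Step 9
Reactants: 11 8-bromo-3,5,7,3',4'-penta-O-benzylcatechin
Product: 12 8-bromo-6-iodo-3,5,7,3',4'-penta-O-benzylcatechin
Conditions: NIS, TFA (cat.), CH2Cl2/MeCN, 0 °C to rt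
Reagents that add atoms: N-iodosuccinimide O=C1CCC(=O)N1I
Why: Electrophilic aromatic iodination can only reach C6, the last open position of the phloroglucinol-type ring A, which is far more activated than ring B.

Step 10
Reactants: 12 8-bromo-6-iodo-3,5,7,3',4'-penta-O-benzylcatechin; 7 4β-[3-formyl-2-hydroxy-4,6-bis(benzyloxy)phenyl]-3-O-TBS-5,7,3',4'-tetra-O-benzylepicatechin
Product: 15 ortho-hydroxy diarylcarbinol joining top unit/middle ring A/8-bromo bottom unit (both carbinol epimers), via arylmagnesium chloride 13 (not isolated), via sodium phenoxide 14 (not isolated)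
Conditions: 12, iPrMgCl·LiCl, THF, −20 to 0 °C; separately 7, NaH, THF, 0 °C; combine, 0 °C to rt; aq NH4Cl
Reagents that add atoms: none
Why: Iodine–magnesium exchange is much faster at C–I than at C–Br, so only C6 is metalated, and Grignard 1,2-addition to the pre-formed phenoxide of the salicylaldehyde gives the carbinol, whose unselective new centre does no harm because it becomes planar in step 14.

Step 11
Reactants: 16 3,4-bis(benzyloxy)benzaldehyde
Product: 17 1,2-bis(benzyloxy)-4-ethynylbenzene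
Conditions: dimethyl (1-diazo-2-oxopropyl)phosphonate, K2CO3, MeOH/THF, rt
Reagents that add atoms: dimethyl (1-diazo-2-oxopropyl)phosphonate CC(=O)C(=[N+]=[N-])P(=O)(OC)OC
Why: Ohira–Bestmann (Seyferth–Gilbert) homologation turns a non-enolisable aromatic aldehyde into the terminal alkyne under mild base that leaves the benzyl ethers alone.

Step 12
Reactants: 17 1,2-bis(benzyloxy)-4-ethynylbenzene
Product: 19 benzyl{[3,4-bis(benzyloxy)phenyl]ethynyl}dimethylsilane, via lithium acetylide 18 (not isolated)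
Conditions: n-BuLi, THF, −78 °C; BnMe2SiCl, −78 °C to rt
Reagents that add atoms: benzyl(chloro)dimethylsilane C[Si](C)(Cl)Cc1ccccc1
Why: Deprotonation of the acidic alkyne C–H followed by C-silylation of the acetylide fixes silicon on the terminal carbon without regiochemical ambiguity.

Step 13
Reactants: 19 benzyl{[3,4-bis(benzyloxy)phenyl]ethynyl}dimethylsilane
Product: 20 (Z)-benzyl{2-[3,4-bis(benzyloxy)phenyl]ethenyl}dimethylsilane
Conditions: H2 (1 atm), Pd/CaCO3 poisoned with Pb(OAc)2, quinoline, EtOAc, rt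
Reagents that add atoms: none
Why: Lindlar semi-hydrogenation delivers both hydrogens to one face of the alkyne and so gives the Z alkene, while the poisoned catalyst spares the benzyl ethers.

Step 14
Reactants: 15 ortho-hydroxy diarylcarbinol (both carbinol epimers); 20 (Z)-benzyl{2-[3,4-bis(benzyloxy)phenyl]ethenyl}dimethylsilane
Product: 22 protected trimer skeleton carrying 3α-SiMe2Bn in the middle unit (2,3-cis-3,4-trans), via ortho-quinone methide 21 (not isolated)
Conditions: 20 (3 equiv), (R)-TRIP [(R)-3,3'-bis(2,4,6-triisopropylphenyl)-BINOL hydrogen phosphate, 10 mol %], 4 Å MS, PhMe, −20 °C to rt, slow addition of 15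
Reagents that add atoms: none
Why: Proposed new method: the phosphoric acid removes water from either epimer of 15 to give the hydrogen-bonded (E)-ortho-quinone methide 21, an electron-poor 1-oxadiene (O1=C8a–C4a=C4) that is most electrophilic at C4, and 20 attacks C4 through its silicon-bearing carbon because the charge then building at C2 is benzylic to a para-benzyloxyaryl group and β to silicon, so C3–C4 bonding runs ahead of O1–C2 bonding within one asynchronous suprafacial [4+2] event. The closest known reaction type is the Brønsted-acid-catalysed inverse-demand hetero-Diels–Alder reaction of ortho-quinone methides from ortho-hydroxybenzhydrols with styrenes, which gives 2,4-diarylchromans, whereas a β-silyl (Z)-styrene and a methide carbon bearing a 2,6-dialkoxyaryl group are untested. Middle ring C closes as a six-membered ring by intermolecular [4π+2π] cycloaddition whose last event is collapse of O1 onto C2, which should outrun loss of silicon because the phenolate oxygen sits beside the developing cation and the bulky phosphate in toluene is a poor nucleophile towards silicon. C2 and C3 become cis because the Z geometry of 20 is carried over suprafacially, and C3 and C4 become trans through the exo transition state, which is expected because the endo space over ring A is closed by the 5-OBn group on one side and the C8 flavanyl group on the other, so silicon lies between H-4 and the catechin aryl. The absolute sense (2α-aryl, 3α-silyl, 4β-aryl) depends on which face of planar 21 is attacked, where the top unit at C8 beside O1 (its C3-OTBS/C2-aryl flank over one face, its ring A over the other) is the resident control element and the chiral phosphate bound at O1 the external one, and a wrong-face adduct would be a separable diastereomer. The step also needs a single oxadiene, which is secured because the oxygen on C8a is the only free phenol, and chemoselectivity against arylation of C4 by electron-rich rings, which is helped by the bromine on bottom C8, the excess of 20 and the slow addition of 15.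

Step 15
Reactants: 22 protected trimer skeleton carrying 3α-SiMe2Bn in the middle unit
Product: 24 protected trimer 3,3''-diol (free 3-OH in top unit/middle unit), via dimethylsilanol 23 (not isolated)
Conditions: TBAF, THF, 0 °C to rt; then KHCO3, 30% H2O2, MeOH/THF, 40 °C
Reagents that add atoms: hydrogen peroxide OO
Why: In this Tamao–Fleming oxidation fluoride cleaves the benzyl–silicon bond and the top 3-O-TBS ether, and the peroxide adduct of the resulting silanol moves C3 from silicon to oxygen with retention to give the 3α-oxygen, while the axial C3–Si bond of the preferred half-chair is gauche to C2–O1 and so is badly aligned for β-elimination of the aryloxide.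

Step 16
Reactants: 24 protected trimer 3,3''-diol; 25 3,4,5-tris(benzyloxy)benzoic acid
Product: 26 fully protected 8-bromo trimer 3,3''-bis(tri-O-benzylgallate)
Conditions: 25 (4 equiv), DCC, DMAP, CH2Cl2, rt
Reagents that add atoms: none
Why: Steglich esterification acylates the only two free hydroxyl groups at oxygen, so no stereocentre is touched and the benzyl-protected bottom 3-oxygen stays out of play.

Step 17
Reactants: 26 fully protected 8-bromo trimer 3,3''-bis(tri-O-benzylgallate)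
Product: 27 CNP0154615.1
Conditions: H2 (1 atm), Pd(OH)2/C, NaOAc (1.1 equiv), THF/MeOH/H2O (degassed), rt
Reagents that add atoms: none
Why: Catalytic hydrogenolysis removes all nineteen O-benzyl groups and the C8 bromine cap in one operation, acetate takes up the HBr so the acid-labile interflavan bonds are not stressed, and the gallate esters and chroman C–O bonds persist at atmospheric pressure.

**Compound list**

1 | (−)-epicatechin | O[C@@H]1Cc2c(O)cc(O)cc2O[C@@H]1c1ccc(O)c(O)c1 | starting material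
2 | 5,7,3',4'-tetra-O-benzyl-(−)-epicatechin | O[C@@H]1Cc2c(OCc9ccccc9)cc(OCc9ccccc9)cc2O[C@@H]1c8ccc(OCc9ccccc9)c(OCc9ccccc9)c8 | intermediate
3 | 3-O-TBS-5,7,3',4'-tetra-O-benzylepicatechin | CC(C)(C)[Si](C)(C)O[C@@H]1Cc2c(OCc9ccccc9)cc(OCc9ccccc9)cc2O[C@@H]1c8ccc(OCc9ccccc9)c(OCc9ccccc9)c8 | intermediate
4 | 4β-(2-ethoxyethoxy)-3-O-TBS-5,7,3',4'-tetra-O-benzylepicatechin | CC(C)(C)[Si](C)(C)O[C@@H]1[C@@H](OCCOCC)c2c(OCc9ccccc9)cc(OCc9ccccc9)cc2O[C@@H]1c8ccc(OCc9ccccc9)c(OCc9ccccc9)c8 | intermediate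
5 | 3,5-bis(benzyloxy)phenol | Oc1cc(OCc2ccccc2)cc(OCc2ccccc2)c1 | starting material
6 | 4β-[2-hydroxy-4,6-bis(benzyloxy)phenyl]-3-O-TBS-5,7,3',4'-tetra-O-benzylepicatechin | CC(C)(C)[Si](C)(C)O[C@@H]1[C@@H](c3c(OCc9ccccc9)cc(OCc9ccccc9)cc3O)c2c(OCc9ccccc9)cc(OCc9ccccc9)cc2O[C@@H]1c8ccc(OCc9ccccc9)c(OCc9ccccc9)c8 | intermediate
7 | 4β-[3-formyl-2-hydroxy-4,6-bis(benzyloxy)phenyl]-3-O-TBS-5,7,3',4'-tetra-O-benzylepicatechin | CC(C)(C)[Si](C)(C)O[C@@H]1[C@@H](c3c(OCc9ccccc9)cc(OCc9ccccc9)c(C=O)c3O)c2c(OCc9ccccc9)cc(OCc9ccccc9)cc2O[C@@H]1c8ccc(OCc9ccccc9)c(OCc9ccccc9)c8 | intermediate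
8 | (+)-catechin | O[C@H]1Cc2c(O)cc(O)cc2O[C@@H]1c1ccc(O)c(O)c1 | starting material
9 | 5,7,3',4'-tetra-O-benzyl-(+)-catechin | O[C@H]1Cc2c(OCc9ccccc9)cc(OCc9ccccc9)cc2O[C@@H]1c8ccc(OCc9ccccc9)c(OCc9ccccc9)c8 | intermediate
10 | 3,5,7,3',4'-penta-O-benzyl-(+)-catechin | c1c(OCc9ccccc9)cc2c(c1OCc9ccccc9)C[C@H](OCc9ccccc9)[C@@H](c8ccc(OCc9ccccc9)c(OCc9ccccc9)c8)O2 | intermediate
11 | 8-bromo-3,5,7,3',4'-penta-O-benzylcatechin | c1c(OCc9ccccc9)c(Br)c2c(c1OCc9ccccc9)C[C@H](OCc9ccccc9)[C@@H](c8ccc(OCc9ccccc9)c(OCc9ccccc9)c8)O2 | intermediate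
12 | 8-bromo-6-iodo-3,5,7,3',4'-penta-O-benzylcatechin | Ic1c(OCc9ccccc9)c(Br)c2c(c1OCc9ccccc9)C[C@H](OCc9ccccc9)[C@@H](c8ccc(OCc9ccccc9)c(OCc9ccccc9)c8)O2 | intermediate
13 | (8-bromo-penta-O-benzylcatechin-6-yl)magnesium chloride (LiCl complex) | Cl[Mg]c1c(OCc9ccccc9)c(Br)c2c(c1OCc9ccccc9)C[C@H](OCc9ccccc9)[C@@H](c8ccc(OCc9ccccc9)c(OCc9ccccc9)c8)O2 | intermediate
14 | sodium phenoxide of 7 | CC(C)(C)[Si](C)(C)O[C@@H]1[C@@H](c3c(OCc9ccccc9)cc(OCc9ccccc9)c(C=O)c3[O-])c2c(OCc9ccccc9)cc(OCc9ccccc9)cc2O[C@@H]1c8ccc(OCc9ccccc9)c(OCc9ccccc9)c8.[Na+] | intermediate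
15 | ortho-hydroxy diarylcarbinol: top unit C4β on C8, free OH on C8a, CH(OH) on C4a bound to C6 of the 8-bromo bottom unit (carbinol epimers) | CC(C)(C)[Si](C)(C)O[C@@H]1[C@@H](c3c(OCc9ccccc9)cc(OCc9ccccc9)c(C(O)c5c(OCc9ccccc9)c(Br)c6c(c5OCc9ccccc9)C[C@H](OCc9ccccc9)[C@@H](c8ccc(OCc9ccccc9)c(OCc9ccccc9)c8)O6)c3O)c2c(OCc9ccccc9)cc(OCc9ccccc9)cc2O[C@@H]1c8ccc(OCc9ccccc9)c(OCc9ccccc9)c8 | intermediate
16 | 3,4-bis(benzyloxy)benzaldehyde | O=Cc1ccc(OCc2ccccc2)c(OCc2ccccc2)c1 | starting material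
17 | 1,2-bis(benzyloxy)-4-ethynylbenzene | C#Cc8ccc(OCc9ccccc9)c(OCc9ccccc9)c8 | intermediate
18 | lithium [3,4-bis(benzyloxy)phenyl]acetylide | [Li]C#Cc8ccc(OCc9ccccc9)c(OCc9ccccc9)c8 | intermediate
19 | benzyl{[3,4-bis(benzyloxy)phenyl]ethynyl}dimethylsilane | C[Si](C)(Cc9ccccc9)C#Cc8ccc(OCc9ccccc9)c(OCc9ccccc9)c8 | intermediate
20 | (Z)-benzyl{2-[3,4-bis(benzyloxy)phenyl]ethenyl}dimethylsilane | C[Si](C)(Cc9ccccc9)\C=C/c8ccc(OCc9ccccc9)c(OCc9ccccc9)c8 | intermediate
21 | (E)-ortho-quinone methide of middle ring A (C8a=O, C4a=C4, catechin aryl anti to C8a) | CC(C)(C)[Si](C)(C)O[C@@H]1[C@@H](C3=C(OCc9ccccc9)C=C(OCc9ccccc9)/C(=C\c5c(OCc9ccccc9)c(Br)c6c(c5OCc9ccccc9)C[C@H](OCc9ccccc9)[C@@H](c8ccc(OCc9ccccc9)c(OCc9ccccc9)c8)O6)C3=O)c2c(OCc9ccccc9)cc(OCc9ccccc9)cc2O[C@@H]1c8ccc(OCc9ccccc9)c(OCc9ccccc9)c8 | intermediate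
22 | [3-O-TBS-tetra-O-benzylepicatechin]-(4β→8)-[3-deoxy-3α-(benzyldimethylsilyl)-tetra-O-benzylepicatechin]-(4β→6)-[8-bromo-penta-O-benzylcatechin] | CC(C)(C)[Si](C)(C)O[C@@H]1[C@@H](c3c(OCc9ccccc9)cc(OCc9ccccc9)c4c3O[C@H](c8ccc(OCc9ccccc9)c(OCc9ccccc9)c8)[C@H]([Si](C)(C)Cc9ccccc9)[C@H]4c5c(OCc9ccccc9)c(Br)c6c(c5OCc9ccccc9)C[C@H](OCc9ccccc9)[C@@H](c8ccc(OCc9ccccc9)c(OCc9ccccc9)c8)O6)c2c(OCc9ccccc9)cc(OCc9ccccc9)cc2O[C@@H]1c8ccc(OCc9ccccc9)c(OCc9ccccc9)c8 | intermediate
23 | middle-unit 3α-(hydroxydimethylsilyl) trimer with free top 3-OH | O[C@@H]1[C@@H](c3c(OCc9ccccc9)cc(OCc9ccccc9)c4c3O[C@H](c8ccc(OCc9ccccc9)c(OCc9ccccc9)c8)[C@H]([Si](C)(C)O)[C@H]4c5c(OCc9ccccc9)c(Br)c6c(c5OCc9ccccc9)C[C@H](OCc9ccccc9)[C@@H](c8ccc(OCc9ccccc9)c(OCc9ccccc9)c8)O6)c2c(OCc9ccccc9)cc(OCc9ccccc9)cc2O[C@@H]1c8ccc(OCc9ccccc9)c(OCc9ccccc9)c8 | intermediate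
24 | [tetra-O-benzylepicatechin]-(4β→8)-[tetra-O-benzylepicatechin]-(4β→6)-[8-bromo-penta-O-benzylcatechin], 3,3''-diol | O[C@@H]1[C@@H](c3c(OCc9ccccc9)cc(OCc9ccccc9)c4c3O[C@H](c8ccc(OCc9ccccc9)c(OCc9ccccc9)c8)[C@H](O)[C@H]4c5c(OCc9ccccc9)c(Br)c6c(c5OCc9ccccc9)C[C@H](OCc9ccccc9)[C@@H](c8ccc(OCc9ccccc9)c(OCc9ccccc9)c8)O6)c2c(OCc9ccccc9)cc(OCc9ccccc9)cc2O[C@@H]1c8ccc(OCc9ccccc9)c(OCc9ccccc9)c8 | intermediate
25 | 3,4,5-tris(benzyloxy)benzoic acid | OC(=O)c1cc(OCc2ccccc2)c(OCc2ccccc2)c(OCc2ccccc2)c1 | starting material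
26 | 3,3''-bis-O-(tri-O-benzylgalloyl) derivative of 24 | O=C(O[C@@H]1[C@@H](c3c(OCc9ccccc9)cc(OCc9ccccc9)c4c3O[C@H](c8ccc(OCc9ccccc9)c(OCc9ccccc9)c8)[C@H](OC(=O)c7cc(OCc9ccccc9)c(OCc9ccccc9)c(OCc9ccccc9)c7)[C@H]4c5c(OCc9ccccc9)c(Br)c6c(c5OCc9ccccc9)C[C@H](OCc9ccccc9)[C@@H](c8ccc(OCc9ccccc9)c(OCc9ccccc9)c8)O6)c2c(OCc9ccccc9)cc(OCc9ccccc9)cc2O[C@@H]1c8ccc(OCc9ccccc9)c(OCc9ccccc9)c8)c7cc(OCc9ccccc9)c(OCc9ccccc9)c(OCc9ccccc9)c7 | intermediate
27 | CNP0154615.1, epicatechin 3-O-gallate-(4β→8)-epicatechin 3-O-gallate-(4β→6)-catechin | O=C(O[C@@H]1[C@@H](c2c(O)cc(O)c3c2O[C@H](c2ccc(O)c(O)c2)[C@H](OC(=O)c2cc(O)c(O)c(O)c2)[C@H]3c2c(O)cc3c(c2O)C[C@H](O)[C@@H](c2ccc(O)c(O)c2)O3)c2c(O)cc(O)cc2O[C@@H]1c1ccc(O)c(O)c1)c1cc(O)c(O)c(O)c1 | target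

**Step count**

- Total step count: 17.
- Longest linear sequence: 10 steps (1, 2, 3, 4, 5, 10, 14, 15, 16, 17).

**Steps most likely to fail**

**1. Step 14.**

Several processes may go wrong:
- Silicon may be lost from the β-silyl benzylic cation before O1 closes, which gives vinylation of C4 instead of cycloaddition.
- C3–C4 bond formation may be sluggish at a methide carbon flanked by four ortho substituents.
- The reaction may leak through the endo mode that styrenes usually prefer.
- Facial selectivity may be poor.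
- The methide may be arylated by ring A of a second molecule.

The fallback builds the same skeleton by known cationic flavanyl couplings. It sets out from 4 and 11 and comes back to the route at 24. Compound 4 is treated with 2,6-dimethylbenzenethiol and BF3·OEt2 (CH2Cl2, −78 °C) to give 4β-(2,6-dimethylphenylthio)-3-O-TBS-tetra-O-benzylepicatechin F1. An excess of F1 then acts as the C8 nucleophile towards a second portion of 4 under BF3·OEt2, a hard Lewis acid that leaves the thioether alone, and this gives the (4β→8) dimer 4''-thioether F2. Soft thiophilic activation of F2 (I2, Ag2O, CH2Cl2, −78 °C) in the presence of excess 11, whose bromine cap leaves only C6 open, gives the 3,3''-bis-O-TBS trimer F3. TBAF in THF removes both silyl ethers and delivers 24.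

**2. Step 15.**

Fluoride activation of silicon may trigger β-elimination of the aryloxide O1 and so open ring C. The oxidation may also stall at a C3 that is hemmed in by the C2 and C4 aryl groups.

The fallback gives up the silicon surrogate and assembles pre-galloylated monomers from the bottom upwards. It sets out from 2, 25 and 11 and comes back at 26. Steglich esterification of 2 with 25 gives tetra-O-benzylepicatechin 3-O-(tri-O-benzylgallate) F4. DDQ with 2-ethoxyethanol gives its 4β-(2-ethoxyethoxy) derivative F5. TMSOTf-promoted coupling of F5 with excess 11 gives the (4β→6) dimer monogallate F6, with the 3-O-acyl group keeping the attack on the β-face. A second TMSOTf coupling of F5 with excess F6, which reacts at the free C8 of its upper unit, gives 26.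

**3. Step 10.**

Addition to the electron-rich, doubly ortho-substituted phenoxide aldehyde may be slow, so that the hindered aryl Grignard reagent is protonated before it can add.

The fallback reverses the polarity of the C4–C4a construction. It sets out from 6 and 12 (through 13) and comes back at 15. Quenching 13 with DMF (Bouveault aldehyde synthesis) gives 8-bromo-penta-O-benzylcatechin-6-carbaldehyde F7. Phenol 6 is converted with EtMgBr (Et2O, then toluene) into its bromomagnesium phenolate F8. In toluene F8 attacks the magnesium-coordinated F7 through its free ortho carbon (ortho-specific hydroxyalkylation of a phenolate by an aromatic aldehyde) and gives 15 directly, which makes step 5 unnecessary.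

**Further compounds**

F1 | step 14 | 4β-(2,6-dimethylphenylthio)-3-O-TBS-tetra-O-benzylepicatechin | CC(C)(C)[Si](C)(C)O[C@@H]1[C@@H](Sc7c(C)cccc7C)c2c(OCc9ccccc9)cc(OCc9ccccc9)cc2O[C@@H]1c8ccc(OCc9ccccc9)c(OCc9ccccc9)c8
F2 | step 14 | (4β→8) dimer 4''-thioether | CC(C)(C)[Si](C)(C)O[C@@H]1[C@@H](c3c(OCc9ccccc9)cc(OCc9ccccc9)c4c3O[C@H](c8ccc(OCc9ccccc9)c(OCc9ccccc9)c8)[C@H](O[Si](C)(C)C(C)(C)C)[C@H]4Sc7c(C)cccc7C)c2c(OCc9ccccc9)cc(OCc9ccccc9)cc2O[C@@H]1c8ccc(OCc9ccccc9)c(OCc9ccccc9)c8
F3 | step 14 | 3,3''-bis-O-TBS trimer | CC(C)(C)[Si](C)(C)O[C@@H]1[C@@H](c3c(OCc9ccccc9)cc(OCc9ccccc9)c4c3O[C@H](c8ccc(OCc9ccccc9)c(OCc9ccccc9)c8)[C@H](O[Si](C)(C)C(C)(C)C)[C@H]4c5c(OCc9ccccc9)c(Br)c6c(c5OCc9ccccc9)C[C@H](OCc9ccccc9)[C@@H](c8ccc(OCc9ccccc9)c(OCc9ccccc9)c8)O6)c2c(OCc9ccccc9)cc(OCc9ccccc9)cc2O[C@@H]1c8ccc(OCc9ccccc9)c(OCc9ccccc9)c8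
F4 | step 15 | tetra-O-benzylepicatechin 3-O-(tri-O-benzylgallate) | O=C(O[C@@H]1Cc2c(OCc9ccccc9)cc(OCc9ccccc9)cc2O[C@@H]1c8ccc(OCc9ccccc9)c(OCc9ccccc9)c8)c7cc(OCc9ccccc9)c(OCc9ccccc9)c(OCc9ccccc9)c7
F5 | step 15 | 4β-(2-ethoxyethoxy) derivative of F4 | O=C(O[C@@H]1[C@@H](OCCOCC)c2c(OCc9ccccc9)cc(OCc9ccccc9)cc2O[C@@H]1c8ccc(OCc9ccccc9)c(OCc9ccccc9)c8)c7cc(OCc9ccccc9)c(OCc9ccccc9)c(OCc9ccccc9)c7
F6 | step 15 | (4β→6) dimer monogallate | O=C(O[C@@H]1[C@@H](c5c(OCc9ccccc9)c(Br)c6c(c5OCc9ccccc9)C[C@H](OCc9ccccc9)[C@@H](c8ccc(OCc9ccccc9)c(OCc9ccccc9)c8)O6)c2c(OCc9ccccc9)cc(OCc9ccccc9)cc2O[C@@H]1c8ccc(OCc9ccccc9)c(OCc9ccccc9)c8)c7cc(OCc9ccccc9)c(OCc9ccccc9)c(OCc9ccccc9)c7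
F7 | step 10 | 8-bromo-penta-O-benzylcatechin-6-carbaldehyde | O=Cc1c(OCc9ccccc9)c(Br)c2c(c1OCc9ccccc9)C[C@H](OCc9ccccc9)[C@@H](c8ccc(OCc9ccccc9)c(OCc9ccccc9)c8)O2
F8 | step 10 | bromomagnesium phenolate of 6 | CC(C)(C)[Si](C)(C)O[C@@H]1[C@@H](c3c(OCc9ccccc9)cc(OCc9ccccc9)cc3O[Mg]Br)c2c(OCc9ccccc9)cc(OCc9ccccc9)cc2O[C@@H]1c8ccc(OCc9ccccc9)c(OCc9ccccc9)c8
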